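**Retrosynthetic overview**
1. Cut the C2–CH2 bond of the target. The chromone C2, normally the electrophilic β-carbon of the vinylogous ester, is used as a nucleophile: a C2-zinc chromone (β-acylvinyl / α-alkoxyvinyl anion, a masked acyl anion of the latent 1,3-diketone) is joined to a primary alkyl bromide.
2. The nucleophile comes from 6,7-dimethoxychromone by C2–H zincation; the electrophile is the silyl-protected 4-(2-bromoethyl)-2-methoxyphenol.
3. Only the pyranone ring is built (first, from the 2'-hydroxyacetophenone and a one-carbon amide acetal); both benzene rings are bought.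
4. The bromide comes from homovanillyl alcohol in one pot (Appel bromination, then silylation); the silyl group is removed in the coupling pot.

Assumption: the target SMILES contains no stereocentre and no stereogenic double bond, so the compound is achiral and no stereocontrol is needed.

**Route**

Step 1
Reactants: 1 1-(2-hydroxy-4,5-dimethoxyphenyl)ethan-1-one
Product: 3 6,7-dimethoxy-4H-chromen-4-one, via enaminone 2 (not isolated)
Conditions: DMF-DMA (2 equiv), toluene, 100 °C, 3 h; concentrate; then conc. HCl, CH2Cl2, 40 °C, 1 h
Reagents that add atoms: N,N-dimethylformamide dimethyl acetal, COC(OC)N(C)C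
Why: condensation of the acetyl CH3 with the amide acetal gives the enaminone, and acid then triggers intramolecular oxa-Michael addition of the phenol and loss of dimethylamine (addition–elimination, the standard enaminone chromone synthesis); no stereocentre is formed.

Step 2
Reactants: 4 4-(2-hydroxyethyl)-2-methoxyphenol (homovanillyl alcohol)
Product: 6 tert-butyl[4-(2-bromoethyl)-2-methoxyphenoxy]dimethylsilane, via bromophenol 5 (not isolated)
Conditions: CBr4 (1.3 equiv), PPh3 (1.3 equiv), CH2Cl2, 0 °C to rt, 1 h; then imidazole (3 equiv), TBSCl (1.3 equiv), rt, 3 h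
Reagents that add atoms: carbon tetrabromide, BrC(Br)(Br)Br; tert-butyldimethylsilyl chloride, CC(C)(C)[Si](C)(C)Cl
Why: the Appel reaction brominates only the primary alcohol by SN2 displacement of its alkoxyphosphonium (the phenol cannot be displaced), and imidazole-promoted silylation then masks the acidic phenol, which would otherwise protonate the organozinc of step 3; no stereocentre is formed.

Step 3
Reactants: 3 6,7-dimethoxy-4H-chromen-4-one; 6 tert-butyl[4-(2-bromoethyl)-2-methoxyphenoxy]dimethylsilane
Product: 9 2-[2-(4-hydroxy-3-methoxyphenyl)ethyl]-6,7-dimethoxy-4H-chromen-4-one, via bis(chromon-2-yl)zinc 7 (not isolated), via silyl ether 8 (not isolated)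
Conditions: 3 (1.4 equiv), TMP2Zn·2MgCl2·2LiCl (0.7 equiv; TMP = 2,2,6,6-tetramethylpiperidide), THF, 25 °C, 1 h; then 6 (1.0 equiv), Pd2(dba)3 (2 mol %), PCyp3 (8 mol %), N-methylimidazole (1.2 equiv), THF/NMP 2:1, 80 °C, 14 h; then AcOH (6 equiv), TBAF (3 equiv), 25 °C, 2 h
Reagents that add atoms: none
Why: Proposed new method: the magnesium-complexed zinc amide removes the most acidic C–H (C2, next to the ring oxygen and vinylogous to the MgCl2-activated C4 carbonyl, which is also blocked from directing the base to C3) to give a C2-zinc chromone in which the normally electrophilic C2 is the nucleophile; the primary alkyl bromide adds to zerovalent palladium carrying the bulky, electron-rich PCyp3 by SN2-type oxidative addition, N-methylimidazole-assisted transmetalation of the chromonyl group and fast sp2–sp3 reductive elimination outrun β-hydride elimination, and buffered fluoride then cleaves the aryl silyl ether; the closest known reactions are directed C2 zincation of chromones followed by Negishi arylation and the Negishi coupling of alkenylzinc reagents with unactivated primary alkyl bromides; no stereocentre is formed.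

**Compound list**
1 | 1-(2-hydroxy-4,5-dimethoxyphenyl)ethan-1-one | CC(=O)c1cc(OC)c(OC)cc1O | starting material
2 | (E)-3-(dimethylamino)-1-(2-hydroxy-4,5-dimethoxyphenyl)prop-2-en-1-one | CN(C)/C=C/C(=O)c1cc(OC)c(OC)cc1O | intermediate
3 | 6,7-dimethoxy-4H-chromen-4-one | COc1cc2occc(=O)c2cc1OC | intermediate
4 | 4-(2-hydroxyethyl)-2-methoxyphenol | COc1cc(CCO)ccc1O | starting material
5 | 4-(2-bromoethyl)-2-methoxyphenol | COc1cc(CCBr)ccc1O | intermediate
6 | tert-butyl[4-(2-bromoethyl)-2-methoxyphenoxy]dimethylsilane | COc1cc(CCBr)ccc1O[Si](C)(C)C(C)(C)C | intermediate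
7 | bis(6,7-dimethoxy-4-oxo-4H-chromen-2-yl)zinc (as its MgCl2/LiCl complex) | COc1cc2oc([Zn]c3cc(=O)c4cc(OC)c(OC)cc4o3)cc(=O)c2cc1OC | intermediate
8 | 2-{2-[4-(tert-butyldimethylsilyloxy)-3-methoxyphenyl]ethyl}-6,7-dimethoxy-4H-chromen-4-one | COc1cc(CCc2cc(=O)c3cc(OC)c(OC)cc3o2)ccc1O[Si](C)(C)C(C)(C)C | intermediate
9 | 2-[2-(4-hydroxy-3-methoxyphenyl)ethyl]-6,7-dimethoxy-4H-chromen-4-one | COc1cc(CCc2cc(=O)c3cc(OC)c(OC)cc3o2)ccc1O | target

**Step count**
Total: 3 steps (three isolations). Longest linear sequence: 2 steps (step 1 then step 3, or step 2 then step 3).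

**Steps most likely to fail, with fallbacks**

Step 3 is the main risk. The phenethyl–palladium intermediate has benzylic β-hydrogens and may give the styrene, the electron-poor chromonyl zinc may transmetalate slowly, and the zinc species may not survive 80 °C. The fallback sets out from 7. Quenching 7 with I2 (THF, 0 °C) gives 2-iodo-6,7-dimethoxy-4H-chromen-4-one F1. F1 and bromide 6 are then joined by a nickel-catalysed reductive cross-electrophile coupling (NiBr2·glyme 10 mol %, 4,4'-di-tert-butyl-2,2'-bipyridine 10 mol %, Zn dust 2 equiv, NaI 25 mol %, DMA, 60 °C), a radical-chain process that avoids both the alkylpalladium and a preformed organometallic. This gives 8, where the route is rejoined (AcOH/TBAF to 9).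

Step 2 is the next risk. The bromophosphonium reagent may be consumed by the free phenol, or the one-pot silylation may be incomplete in the presence of phosphorus by-products. The fallback sets out from 4. Both hydroxyls are silylated (TBSCl 2.4 equiv, imidazole, DMF, rt) to give tert-butyl{4-[2-(tert-butyldimethylsilyloxy)ethyl]-2-methoxyphenoxy}dimethylsilane F2. Ph3PBr2 (1.05 equiv, CH2Cl2, 0 °C) then converts only the primary alkyl silyl ether directly into the bromide, since the aryl silyl ether cannot undergo SN2 at carbon. This arrives at 6.

Step 1 is the least risky. Possible problems are O-methylation of the phenol by the amide acetal or incomplete cyclisation. The fallback sets out from 1. Claisen formylation (ethyl formate, NaH, THF, 0 °C to rt) gives 2-hydroxy-6,7-dimethoxychroman-4-one F3, the racemic cyclic hemiacetal of the β-ketoaldehyde. Acid dehydration (conc. HCl, AcOH, 60 °C) then gives 3.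

**Further compounds**
F1 | step 3 | 2-iodo-6,7-dimethoxy-4H-chromen-4-one | COc1cc2oc(I)cc(=O)c2cc1OC
F2 | step 2 | tert-butyl{4-[2-(tert-butyldimethylsilyloxy)ethyl]-2-methoxyphenoxy}dimethylsilane | COc1cc(CCO[Si](C)(C)C(C)(C)C)ccc1O[Si](C)(C)C(C)(C)C
F3 | step 1 | 2-hydroxy-6,7-dimethoxychroman-4-one (racemic hemiacetal) | COc1cc2OC(O)CC(=O)c2cc1OC
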